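Readings and results were generated by integration from invented constants.

I reckon these flasks by one ratio: how long a Z molecule lasts, over how long a Q molecule waits for J.

| setting | alpha | beta | dusk | dawn | summer |
|---|---|---|---|---|---|
| Q | 0.10 M | 0.10 M | 0.10 M | 0.10 M | 0.10 M |
| J | 0.11 M | 0.34 M | 0.150 M | 0.0800 M | 0.300 M |
| remark | run made earlier | run made earlier |  |  |  |
| time |  |  | 2.5 d | 2.5 d | 2.5 d |

| run | time / d | Z / % | D / % | Q / % |
|---|---|---|---|---|
| alpha | 0.208 | 7.6 | 0.6 | 91.4 |
| alpha | 0.417 | 14.8 | 0.3 | 84.1 |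
| alpha | 0.625 | 17.4 | 0 | 77.6 |
| alpha | 1.25 | 23.9 | 0.2 | 63.9 |
| alpha | 2.50 | 22.6 | 0.4 | 45.5 |
| beta | 0.208 | 23.2 | 0 | 75.8 |
| beta | 0.417 | 35.7 | 0.2 | 58.9 |
| beta | 0.625 | 43.7 | 0.3 | 45.9 |
| beta | 1.25 | 47.0 | 1.2 | 23.1 |
| beta | 2.50 | 31.7 | 0.7 | 5.9 |

(readings scatter by 0.5 percentage points)

- which of these holds the largest part of the Q at the end of dusk (G / D / Z / X / Q)
- which of these holds the largest part of the Q at the end of dawn (G / D / Z / X / Q)
- which of these holds the largest part of the Q at the end of summer (G / D / Z / X / Q)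
- Z at the end of dusk, in percent of the Q charged

A Q molecule takes up J and becomes Z, with L beside it. A Z may then go to E, or take up more J on the way to X, D and G. The one further adduct read is D, and it is faint, 1.2 % in beta at 1.25 d, so I count Q lost minus Z gained as Z's loss. From 1.25 d to 2.50 d that gives Z a half-life of 1.05 d in beta and 1.02 d in alpha, with J charged at 0.34 M against 0.11 M. So J seems to have little say at this fork.

Q's wait does depend on J. Beta, with J in excess and Q's loss nearly pseudo-first-order, gives a Q half-life of 1.16 d when scaled to dusk's charge of J. The ratio is therefore 0.904 for dusk; this is ρ, Z's half-life over Q's half-life at the J charged. It is 0.482 for dawn and 1.81 for summer. Taken at the J present, it sinks as J is used, and dusk's Q can take 66.7 % of the J charged. I therefore expect Q narrowly ahead in dusk, clearly ahead in dawn, and Z ahead in summer.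

The forecast names Q, Q and Z in that order, and puts Z at 25.2 % (23.7 % to 26.7 %) at the end of dusk, holding that “Z is lost first order to E”.

Dusk ends with Q at 33.7 % and Z at 27.3 %, dawn with Q at 57.6 %, and summer with Z at 32.0 %.

Q + J → Z + L (k = 0.170 L mol⁻¹ h⁻¹); J + Z → X + L (k = 0.00670 L mol⁻¹ h⁻¹); J + X → D + L (k = 0.700 L mol⁻¹ h⁻¹); J + D → G + L (k = 0.270 L mol⁻¹ h⁻¹); Z → E (k = 0.0250 h⁻¹) In dusk, Z is made 1.99 times as fast as it is used at 0.751 d, and 0.668 times as fast at 2.50 d, each step taken net. Taken at the J left at 2.50 d, ρ is 0.491 in dusk and 0.785 in the neighbour with Q cut to 0.025 M, which keeps 87 % of its J and ends with Z at 31.5 %, above Q at 24.5 %.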